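## Structural features

Rhoiptelol B is a cyclised diarylheptanoid. Its tetrahydropyran (ring atoms O1, C2, C3, C4, C5, C6) carries a 4-hydroxy-3-methoxyphenyl (guaiacyl) ring on C2, a hydroxyl on C4 and, on C6, the arm C7(OH)–C8H2 that ends in a 4-hydroxyphenyl ring. The four stereocentres are 2R, 4S, 6S and 7S. The C2 and C6 substituents are cis and equatorial, and the C4 hydroxyl is trans to both and therefore axial. C6 and C7 are adjacent; in the open chain the C6/C7 oxygens are syn and the C4/C6 oxygens are 1,3-syn. The fragile element is the O1–C2 bond, a benzylic ether para to a phenolic oxygen: it ionises under acid and is exposed under hydrogenolysis. The real difficulty is to tell three secondary oxygens apart (C4, C6, C7), of which only the one on C6 may become the ring oxygen, and to control the C6/C7 pair and the remote C4 centre. The key step turns the lability of O1–C2 into an advantage: a C2 cation, stabilised by the para oxygen of the guaiacyl ring (the meta methoxy group gives no resonance help), is captured by the C6 hydroxyl. Because the new ether can re-ionise, the ring should settle into the 2,6-cis diequatorial chair whatever the configuration of the C2 alcohol was.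

## Logic of the disconnections

21 ⇒ 20. The four O–Si bonds are cut. All protecting groups are silyl, so one fluoride treatment should finish the synthesis and no hydrogenolysis is run next to the O1–C2 benzylic ether. The forward step only has to avoid acid and strong base.

20 ⇒ 18. The O1–C2 bond is cut. This removes the ring and the C2 stereocentre at once and leaves an open 1,5-diol whose C2 configuration is irrelevant. The forward step demands that the C6 hydroxyl is the only free nucleophile, that the silyl ethers survive a catalytic acid, and that the closure is reversible.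

18 ⇒ 17. The C2–H bond is cut (carbinol back to aryl ketone). Nothing is gained in stereochemistry, but 17 is the direct product of an aryl addition to a lactone. The forward reduction needs no selectivity.

17 ⇒ 13 + 15. The C2–aryl bond is cut. The guaiacyl ring leaves as an aryl nucleophile (16, made from 15). The acyl partner 13 is a δ-lactone whose ring oxygen is the C6 oxygen, so this oxygen never needs a protecting group and is freed in the very step that installs the aryl group. The forward step demands a single addition to the lactone carbonyl.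

15 ⇒ 14. One O–Si bond is cut; the phenol of 14 only has to be masked against the organolithium.

13 ⇒ 12 ⇒ 10. The C4 silyl ether and then the C4–O bond are cut. The C4 oxygen becomes the result of a conjugate addition to an unsaturated lactone, so the existing C6 centre can set C4 across the ring. The forward step must deliver the oxygen trans to the C6 side chain.

10 ⇒ 9 ⇒ 8. The C3=C4 double bond (ring-closing metathesis) and the acyl C2–O1 bond (esterification) are cut. Both are routine and reduce the lactone to a homoallylic alcohol.

8 ⇒ 6. The C5–C6 bond is cut (allyl addition to an aldehyde). This sets C6 next to the existing C7 centre. The forward step must give the syn relationship against the intrinsic Felkin preference, so it needs a strongly directing chiral reagent.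

6 ⇒ 5 ⇒ 4 ⇒ 3 ⇒ 1. These are oxidation-level and protecting-group changes. C7 comes from the α-carbon of 1 by replacement of nitrogen with oxygen with net retention, so no stereocentre has to be created for C7.

## Other disconnections considered

Alternative 1: The cut is at C3–C4 and C4–C5, with C4 as a carbonyl dianion equivalent. In the forward step the lithium anion of silyl dithiane A1 would open aryl oxirane A2 at its CH2 terminus (C3). A polar additive would then trigger a 1,4-Brook shift of silicon onto the new C2 alkoxide, and the regenerated anion would open epoxide A3 at C5 to give A4.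
- In its favour: three fragments and two C–C bonds are joined in one flask, and C6 and C7 arrive ready-made in A3. In convergence this is better than the chosen plan. C2 is uncontrolled in both plans, so on that point they are equal.
- Against it here: A4 has no ring and C4 is at the ketone level. Dithiane removal next to two electron-rich arenes, a hydroxyl-directed 1,3-syn reduction, differentiation of the C4 and C6 hydroxyls and an O1–C2 closure of the same ionising type would all still be needed. A2 is a para-alkoxy styrene oxide, prone to Meinwald rearrangement and to opening at the benzylic carbon.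
- Comparison: structurally it is a chain-building step and complements the ring closure; it does not replace it. Setting C4 by a substrate-directed reduction is about equal to the conjugate addition used here. In step count after the coupling and in functional-group risk it should be worse.

Alternative 2: The cut removes C5–C6 and O1–C2 together. In the forward step silyloxy diene A5 and α-silyloxy aldehyde A6 would combine under a chiral Lewis acid in a hetero-Diels–Alder reaction to give A7, with the endo approach placing the C2 and C6 substituents cis. Hydrolysis of the enol ether and a bulky hydride such as LiBH(sBu)3 would then give the axial C4 alcohol.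
- In its favour: a ring, two bonds and two stereocentres in one step from two fragments of similar size. This is the best step economy of the four plans and clearly better than the chosen one, probably by three or four steps. A6 is the same kind of aldehyde as 6.
- Against it here: the catalyst must impose the C6 configuration syn to the C7 oxygen against the Felkin bias of A6. That is the same mismatched problem as in step 5, but with a less general reagent class. A5 is an acid-sensitive electron-rich styrenyl enol ether. C2 is set kinetically and cannot correct itself in that step, and in A7 the O1–C2 bond is both benzylic and allylic, so it may ionise under the Lewis acid.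
- Comparison: mechanistically it is a concerted, kinetically controlled closure against an ionic, thermodynamically controlled one. Control of C6 rests on a chiral reagent in both plans (equal). Control of C2 should be more dependable in the chosen plan.

Alternative 3: The cut is at C2–C3. In the forward step DDQ would remove hydride from the vanillyl ether CH2 of A8 (the future C2). The resulting oxocarbenium ion would be attacked by the enol acetate terminus through a chair with the C6 substituent equatorial, giving A9.
- In its favour: a ring C–C bond is made from an unfunctionalised benzylic C–H, with no aryl organometallic and no C2 alcohol. In that respect it is better than the chosen plan. Chair oxocarbenium closures are normally cis-selective, so the expected C2 selectivity is equal, kinetic there and thermodynamic here.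
- Against it here: A8 has other oxidisable benzylic sites (C8 next to the 4-benzyloxyphenyl ring and three O-benzyl CH2 groups). The hindered C6 hydroxyl must first be etherified with an acid-labile vanillyl donor, and the enol acetate must be installed. The C4 ketone needs a later reduction. The three benzyl ethers force a final hydrogenolysis next to the O1–C2 benzylic ether.
- Comparison: both plans pass through a C2 cation stabilised by the para oxygen. The step count should be similar. The chosen plan should be safer in chemoselectivity and in the endgame.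

Key step: step 13

Assumption: atoms keep the numbering O1, C2 (guaiacyl-bearing) to C8 in open-chain intermediates too (TIPS = triisopropylsilyl, TBS = tert-butyldimethylsilyl), and the allylborane made from (−)-Ipc2BOMe (isopinocampheyl groups of the (+)-α-pinene series) is taken to add allyl to the Si face of an aldehyde.

## Route

Step 1
Reactants: 1 L-tyrosine
Product: 3 (S)-2-hydroxy-3-(4-hydroxyphenyl)propanoic acid, via α-lactone 2 (not isolated)
Conditions: NaNO2, 1 M H2SO4 (aq), 0 °C to rt
Reagents that add atoms: water, O
Why: Diazotisation of the α-amino acid; the carboxylate displaces N2 with inversion to give α-lactone 2 and water opens it with a second inversion, so the hydroxy acid should keep the S configuration that becomes C7.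

Step 2
Reactants: 3 (S)-2-hydroxy-3-(4-hydroxyphenyl)propanoic acid
Product: 4 methyl (S)-2-hydroxy-3-(4-hydroxyphenyl)propanoate
Conditions: MeOH, H2SO4 (cat.), reflux
Reagents that add atoms: methanol, CO
Why: Fischer esterification; the acidic conditions do not touch the carbinol centre or the phenol.

Step 3
Reactants: 4 methyl (S)-2-hydroxy-3-(4-hydroxyphenyl)propanoate
Product: 5 methyl (S)-2-(TIPSO)-3-[4-(TIPSO)phenyl]propanoate
Conditions: TIPSOTf (2.4 equiv), 2,6-lutidine, CH2Cl2, 0 °C to rt
Reagents that add atoms: triisopropylsilyl trifluoromethanesulfonate, CC(C)[Si](OS(=O)(=O)C(F)(F)F)(C(C)C)C(C)C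
Why: Silylation of the phenol and the secondary alcohol in one operation; TIPS is chosen because the aryl ether tolerates the basic steps ahead and the C7 ether resists acid and 1,2-migration to the C6 oxygen.

Step 4
Reactants: 5 methyl (S)-2-(TIPSO)-3-[4-(TIPSO)phenyl]propanoate
Product: 6 (S)-2-(TIPSO)-3-[4-(TIPSO)phenyl]propanal
Conditions: iBu2AlH (1.1 equiv), CH2Cl2, −78 °C; KNaC4H4O6 (aq)
Reagents that add atoms: none
Why: Partial reduction of an α-silyloxy ester with iBu2AlH at low temperature is a standard route to α-silyloxy aldehydes; the aldehyde should be used at once to avoid epimerisation at C7.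

Step 5
Reactants: 6 (S)-2-(TIPSO)-3-[4-(TIPSO)phenyl]propanal
Product: 8 (2S,3S)-2-(TIPSO)-1-[4-(TIPSO)phenyl]hex-5-en-3-ol, via borinate ester 7 (not isolated)
Conditions: (−)-Ipc2BOMe, allylMgBr, Et2O, 0 °C to rt, Mg salts filtered off; then 6, Et2O, −78 °C; then NaBO3·4H2O, THF–H2O, rt
Reagents that add atoms: B-allyldiisopinocampheylborane of the (+)-α-pinene series (made in the flask from allylmagnesium bromide, C=CC[Mg]Br, and (−)-Ipc2BOMe), C=CCB([C@@H]1C[C@@H]2C[C@H]([C@H]1C)C2(C)C)[C@@H]1C[C@@H]2C[C@H]([C@H]1C)C2(C)C
Why: Brown asymmetric allylboration through a closed chair transition state; the isopinocampheyl groups should direct allyl to the Si face of the aldehyde and set C6 as S, syn to the C7 silyloxy group. The substrate alone would favour the anti (Felkin) product, so the outcome rests on reagent control; the mild perborate work-up spares the aryl silyl ether.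

Step 6
Reactants: 8 (2S,3S)-2-(TIPSO)-1-[4-(TIPSO)phenyl]hex-5-en-3-ol
Product: 9 (2S,3S)-2-(TIPSO)-1-[4-(TIPSO)phenyl]hex-5-en-3-yl acrylate
Conditions: acryloyl chloride, Et3N, DMAP (cat.), CH2Cl2, 0 °C
Reagents that add atoms: acryloyl chloride, C=CC(=O)Cl
Why: O-acylation of the only free hydroxyl; this forms the acyl O1–C2 bond, so that from here on the C6 oxygen is masked as an ester oxygen.

Step 7
Reactants: 9 (2S,3S)-2-(TIPSO)-1-[4-(TIPSO)phenyl]hex-5-en-3-yl acrylate
Product: 10 (S)-6-[(S)-1-(TIPSO)-2-[4-(TIPSO)phenyl]ethyl]-5,6-dihydro-2H-pyran-2-one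
Conditions: second-generation Grubbs catalyst RuCl2(=CHPh)(PCy3)(H2IMes) (5 mol%), CH2Cl2 (0.01 M), 40 °C
Reagents that add atoms: none
Why: Ring-closing metathesis of an acrylate of a homoallylic alcohol, a well-established entry to 6-substituted 5,6-dihydropyran-2-ones; loss of ethylene drives the closure and no stereocentre is involved.

Step 8
Reactants: 10 (S)-6-[(S)-1-(TIPSO)-2-[4-(TIPSO)phenyl]ethyl]-5,6-dihydro-2H-pyran-2-one
Product: 12 (4R,6S)-4-hydroxy-6-[(S)-1-(TIPSO)-2-[4-(TIPSO)phenyl]ethyl]tetrahydro-2H-pyran-2-one, via boryl lactone 11 (not isolated)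
Conditions: B2pin2, CuCl (5 mol%), DPEphos (5 mol%), NaOtBu (10 mol%), MeOH (2 equiv), THF, rt; then NaBO3·4H2O, THF–H2O, rt
Reagents that add atoms: bis(pinacolato)diboron, CC1(C)OB(OC1(C)C)B1OC(C)(C)C(C)(C)O1 (boron of 11); NaBO3·4H2O as its peroxoborate salt, [Na+].[Na+].O[B-]1(O)OO[B-](O)(O)OO1 (oxygen of 12)
Why: Copper-catalysed conjugate borylation of an α,β-unsaturated lactone (methanol protonates the copper enolate), then C–B oxidation with retention. The boryl group should add axially to the half-chair of 10 on the face opposite the equatorial C6 side chain, which gives the 4,6-trans arrangement required for C4.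

Step 9
Reactants: 12 (4R,6S)-4-hydroxy-6-[(S)-1-(TIPSO)-2-[4-(TIPSO)phenyl]ethyl]tetrahydro-2H-pyran-2-one
Product: 13 (4R,6S)-4-(TBSO)-6-[(S)-1-(TIPSO)-2-[4-(TIPSO)phenyl]ethyl]tetrahydro-2H-pyran-2-one
Conditions: TBSCl, imidazole, DMF, rt
Reagents that add atoms: tert-butyldimethylsilyl chloride, CC(C)(C)[Si](C)(C)Cl
Why: Standard silylation of a β-hydroxy lactone under weakly basic conditions that should not cause β-elimination; the ether blocks the C4 oxygen during the organolithium addition.

Step 10
Reactants: 14 4-bromo-2-methoxyphenol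
Product: 15 (4-bromo-2-methoxyphenoxy)triisopropylsilane
Conditions: TIPSCl, imidazole, DMF, rt
Reagents that add atoms: triisopropylsilyl chloride, CC(C)[Si](Cl)(C(C)C)C(C)C
Why: Silylation of the phenol so that the ring can be turned into an organolithium; the same fluoride step that frees the other hydroxyls will remove it.

Step 11
Reactants: 13 (4R,6S)-4-(TBSO)-6-[(S)-1-(TIPSO)-2-[4-(TIPSO)phenyl]ethyl]tetrahydro-2H-pyran-2-one; 15 (4-bromo-2-methoxyphenoxy)triisopropylsilane
Product: 17 (3R,5S,6S)-3-(TBSO)-5-hydroxy-1-[3-methoxy-4-(TIPSO)phenyl]-6-(TIPSO)-7-[4-(TIPSO)phenyl]heptan-1-one, via aryllithium 16 (not isolated)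
Conditions: 15, n-BuLi, THF, −78 °C; then 13, THF, −78 °C; NH4Cl (aq)
Reagents that add atoms: n-butyllithium, [Li]CCCC (lithium of 16 only)
Why: Bromine–lithium exchange, then a single addition of the aryllithium to the lactone carbonyl, as in aryl C-glycoside synthesis; the lithium hemiketal should persist at −78 °C and prevent a second addition. Work-up releases the δ-hydroxy ketone (in equilibrium with its ring tautomer) and frees the C6 hydroxyl without any deprotection step.

Step 12
Reactants: 17 (3R,5S,6S)-3-(TBSO)-5-hydroxy-1-[3-methoxy-4-(TIPSO)phenyl]-6-(TIPSO)-7-[4-(TIPSO)phenyl]heptan-1-one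
Product: 18 (3S,5S,6S)-3-(TBSO)-1-[3-methoxy-4-(TIPSO)phenyl]-6-(TIPSO)-7-[4-(TIPSO)phenyl]heptane-1,5-diol (both epimers at the benzylic carbinol C2 of the route numbering)
Conditions: NaBH4, MeOH–THF, 0 °C
Reagents that add atoms: none
Why: Borohydride reduction of the aryl ketone through its open-chain tautomer; no selectivity at C2 is asked for because step 13 erases that centre, and the silyl ethers are inert.

Step 13
Reactants: 18 (3S,5S,6S)-3-(TBSO)-1-[3-methoxy-4-(TIPSO)phenyl]-6-(TIPSO)-7-[4-(TIPSO)phenyl]heptane-1,5-diol (both C2 epimers)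
Product: 20 (2R,4S,6S)-4-(TBSO)-2-[3-methoxy-4-(TIPSO)phenyl]-6-[(1S)-1-(TIPSO)-2-[4-(TIPSO)phenyl]ethyl]tetrahydro-2H-pyran, via benzylic cation 19 (not isolated)
Conditions: Bi(OTf)3 (5 mol%), CH2Cl2 (0.02 M), 0 °C to rt
Reagents that add atoms: none
Why: The acid turns the benzylic C2 hydroxyl of either epimer of 18 into a leaving group, and loss of water gives cation 19, whose charge is delocalised onto the para silyloxy oxygen as a quinone-methide-like oxocarbenium ion; the 3-methoxy group is meta to C2 and adds nothing by resonance. The only free hydroxyl, on C6, then adds to C2 and forms O1–C2 in a 6-exo-trig closure, since the π-system of the attacked trigonal carbon lies outside the new ring. The closest known reaction type is the acid-catalysed dehydrative etherification of electron-rich benzylic alcohols to 2-aryl tetrahydropyrans. C2 is the one new stereocentre and is set by the C6 centre: in the chair transition state the C6 side chain and the planar aryl cation should both lie equatorial, which gives the 2,6-cis ether with the C4 silyloxy group axial. The product is again a para-oxygenated benzylic ether and should re-ionise under the same conditions, so any 2,6-trans ether returns to 19 and drains into the more stable diequatorial isomer; both epimers of 18 should therefore converge on 20. The step needs site selectivity among the oxygens and a clean cation: the C4 and C7 oxygens are silylated (closure through them would in any case need a four- or seven-membered ring), and high dilution with a catalytic, non-nucleophilic acid at low temperature should hold back elimination to the styrene and intermolecular etherification. TIPS on C7 and on the phenols resists the acid better than TBS, and loss of a silyl group after ring closure would be harmless because all four are removed in step 14.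

Step 14
Reactants: 20 (2R,4S,6S)-4-(TBSO)-2-[3-methoxy-4-(TIPSO)phenyl]-6-[(1S)-1-(TIPSO)-2-[4-(TIPSO)phenyl]ethyl]tetrahydro-2H-pyran
Product: 21 rhoiptelol B, (2R,4S,6S)-2-(4-hydroxy-3-methoxyphenyl)-6-[(1S)-1-hydroxy-2-(4-hydroxyphenyl)ethyl]tetrahydro-2H-pyran-4-ol
Conditions: TBAF (8 equiv), THF, 0 to 40 °C; NH4Cl (aq)
Reagents that add atoms: none
Why: Fluoride-induced cleavage of two aryl TIPS ethers, one secondary TIPS ether and one TBS ether in a single operation; no stereocentre is touched, and the benzylic O1–C2 ether never meets a hydrogenolysis catalyst or a strong acid.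

## Compound list

1 | L-tyrosine | N[C@@H](Cc1ccc(O)cc1)C(=O)O | starting material
2 | (R)-3-(4-hydroxybenzyl)oxiran-2-one (α-lactone, not isolated) | O=C1O[C@@H]1Cc1ccc(O)cc1 | intermediate
3 | (S)-2-hydroxy-3-(4-hydroxyphenyl)propanoic acid | O[C@@H](Cc1ccc(O)cc1)C(=O)O | intermediate
4 | methyl (S)-2-hydroxy-3-(4-hydroxyphenyl)propanoate | COC(=O)[C@@H](O)Cc1ccc(O)cc1 | intermediate
5 | methyl (S)-2-(TIPSO)-3-[4-(TIPSO)phenyl]propanoate | COC(=O)[C@@H](O[Si](C(C)C)(C(C)C)C(C)C)Cc1ccc(O[Si](C(C)C)(C(C)C)C(C)C)cc1 | intermediate
6 | (S)-2-(TIPSO)-3-[4-(TIPSO)phenyl]propanal | O=C[C@@H](O[Si](C(C)C)(C(C)C)C(C)C)Cc1ccc(O[Si](C(C)C)(C(C)C)C(C)C)cc1 | intermediate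
7 | (2S,3S)-2-(TIPSO)-1-[4-(TIPSO)phenyl]hex-5-en-3-yl diisopinocampheylborinate (not isolated) | C=CC[C@H](OB([C@@H]1C[C@@H]2C[C@H]([C@H]1C)C2(C)C)[C@@H]1C[C@@H]2C[C@H]([C@H]1C)C2(C)C)[C@@H](O[Si](C(C)C)(C(C)C)C(C)C)Cc1ccc(O[Si](C(C)C)(C(C)C)C(C)C)cc1 | intermediate
8 | (2S,3S)-2-(TIPSO)-1-[4-(TIPSO)phenyl]hex-5-en-3-ol | C=CC[C@H](O)[C@@H](O[Si](C(C)C)(C(C)C)C(C)C)Cc1ccc(O[Si](C(C)C)(C(C)C)C(C)C)cc1 | intermediate
9 | (2S,3S)-2-(TIPSO)-1-[4-(TIPSO)phenyl]hex-5-en-3-yl acrylate | C=CC[C@H](OC(=O)C=C)[C@@H](O[Si](C(C)C)(C(C)C)C(C)C)Cc1ccc(O[Si](C(C)C)(C(C)C)C(C)C)cc1 | intermediate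
10 | (S)-6-[(S)-1-(TIPSO)-2-[4-(TIPSO)phenyl]ethyl]-5,6-dihydro-2H-pyran-2-one | O=C1C=CC[C@@H]([C@@H](O[Si](C(C)C)(C(C)C)C(C)C)Cc2ccc(O[Si](C(C)C)(C(C)C)C(C)C)cc2)O1 | intermediate
11 | (4R,6S)-4-(4,4,5,5-tetramethyl-1,3,2-dioxaborolan-2-yl)-6-[(S)-1-(TIPSO)-2-[4-(TIPSO)phenyl]ethyl]tetrahydro-2H-pyran-2-one (boron trans to the C6 side chain, not isolated) | O=C1C[C@H](B2OC(C)(C)C(C)(C)O2)C[C@@H]([C@@H](O[Si](C(C)C)(C(C)C)C(C)C)Cc2ccc(O[Si](C(C)C)(C(C)C)C(C)C)cc2)O1 | intermediate
12 | (4R,6S)-4-hydroxy-6-[(S)-1-(TIPSO)-2-[4-(TIPSO)phenyl]ethyl]tetrahydro-2H-pyran-2-one (hydroxyl trans to the C6 side chain) | O=C1C[C@H](O)C[C@@H]([C@@H](O[Si](C(C)C)(C(C)C)C(C)C)Cc2ccc(O[Si](C(C)C)(C(C)C)C(C)C)cc2)O1 | intermediate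
13 | (4R,6S)-4-(TBSO)-6-[(S)-1-(TIPSO)-2-[4-(TIPSO)phenyl]ethyl]tetrahydro-2H-pyran-2-one | O=C1C[C@H](O[Si](C)(C)C(C)(C)C)C[C@@H]([C@@H](O[Si](C(C)C)(C(C)C)C(C)C)Cc2ccc(O[Si](C(C)C)(C(C)C)C(C)C)cc2)O1 | intermediate
14 | 4-bromo-2-methoxyphenol | COc1cc(Br)ccc1O | starting material
15 | (4-bromo-2-methoxyphenoxy)triisopropylsilane | COc1cc(Br)ccc1O[Si](C(C)C)(C(C)C)C(C)C | intermediate
16 | [3-methoxy-4-(TIPSO)phenyl]lithium (not isolated) | COc1cc([Li])ccc1O[Si](C(C)C)(C(C)C)C(C)C | intermediate
17 | (3R,5S,6S)-3-(TBSO)-5-hydroxy-1-[3-methoxy-4-(TIPSO)phenyl]-6-(TIPSO)-7-[4-(TIPSO)phenyl]heptan-1-one (open-chain form; ring–chain tautomer of the same compound expected alongside) | COc1cc(C(=O)C[C@H](O[Si](C)(C)C(C)(C)C)C[C@H](O)[C@@H](O[Si](C(C)C)(C(C)C)C(C)C)Cc2ccc(O[Si](C(C)C)(C(C)C)C(C)C)cc2)ccc1O[Si](C(C)C)(C(C)C)C(C)C | intermediate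
18 | (3S,5S,6S)-3-(TBSO)-1-[3-methoxy-4-(TIPSO)phenyl]-6-(TIPSO)-7-[4-(TIPSO)phenyl]heptane-1,5-diol, both epimers at the benzylic carbinol (C2 of the route numbering); key-step precursor | COc1cc(C(O)C[C@H](O[Si](C)(C)C(C)(C)C)C[C@H](O)[C@@H](O[Si](C(C)C)(C(C)C)C(C)C)Cc2ccc(O[Si](C(C)C)(C(C)C)C(C)C)cc2)ccc1O[Si](C(C)C)(C(C)C)C(C)C | intermediate
19 | C2 benzylic cation derived from 18 (not isolated) | COc1cc([CH+]C[C@H](O[Si](C)(C)C(C)(C)C)C[C@H](O)[C@@H](O[Si](C(C)C)(C(C)C)C(C)C)Cc2ccc(O[Si](C(C)C)(C(C)C)C(C)C)cc2)ccc1O[Si](C(C)C)(C(C)C)C(C)C | intermediate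
20 | (2R,4S,6S)-4-(TBSO)-2-[3-methoxy-4-(TIPSO)phenyl]-6-[(1S)-1-(TIPSO)-2-[4-(TIPSO)phenyl]ethyl]tetrahydro-2H-pyran (2,6-cis, C4 oxygen axial); key-step product | COc1cc([C@H]2C[C@H](O[Si](C)(C)C(C)(C)C)C[C@@H]([C@@H](O[Si](C(C)C)(C(C)C)C(C)C)Cc3ccc(O[Si](C(C)C)(C(C)C)C(C)C)cc3)O2)ccc1O[Si](C(C)C)(C(C)C)C(C)C | intermediate
21 | rhoiptelol B, (2R,4S,6S)-2-(4-hydroxy-3-methoxyphenyl)-6-[(1S)-1-hydroxy-2-(4-hydroxyphenyl)ethyl]tetrahydro-2H-pyran-4-ol | COc1cc([C@H]2C[C@H](O)C[C@@H]([C@@H](O)Cc3ccc(O)cc3)O2)ccc1O | target

## Step count and least certain steps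

Total step count: 14. Longest linear sequence: 13 steps (steps 1 to 9 and 11 to 14); step 10 is a one-step side branch that prepares 15.

Step 13 (key step). Most likely to go wrong: cation 19 may lose a proton towards C3 instead of being captured. The resulting styrene is an allylic silyl ether that could ionise further at C4. The acid may also strip the C4 TBS group before closure, or the trans ether may equilibrate too slowly under conditions mild enough for the silyl groups. The fallback avoids the free acyclic cation. It sets out from 17: with Et3SiH and BF3·OEt2 in CH2Cl2–MeCN at −78 to −30 °C, the ring tautomer of 17 should ionise to the cyclic 2-aryl oxocarbenium ion. The silane should deliver hydride axially to the half-chair that keeps the C6 side chain pseudo-equatorial, which places the aryl group equatorial. This reductive etherification, of the aryl C-glycoside type, comes back to the route at 20. It makes no new compound (entry F0).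

Step 8. Most likely to go wrong: insufficient facial discrimination in the boryl addition, or base-induced opening or β-elimination of the lactone during the oxidation. The fallback changes the way the C4 oxygen is introduced. It sets out from 10: nucleophilic epoxidation (H2O2, NaOH, MeOH, 0 °C, then mild acid to re-close any opened lactone) should occur anti to the C6 side chain and give the trans-epoxy lactone F1. Reductive opening at the α-carbon with phenylselenide ((PhSe)2, NaBH4, AcOH, EtOH) should then leave the C4–O bond intact. This comes back to the route at 12.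

Step 5. Most likely to go wrong: erosion of reagent control in this mismatched pairing (the aldehyde itself prefers the anti product), or epimerisation of the α-silyloxy aldehyde before it reacts. The fallback turns the substrate bias into an asset. It sets out from 6: allyltrimethylsilane with BF3·OEt2 in CH2Cl2 at −78 °C should give the Felkin product, the C6 epimer (2S,3R)-2-(TIPSO)-1-[4-(TIPSO)phenyl]hex-5-en-3-ol F2. A Mitsunobu esterification with acrylic acid (PPh3, DIAD, THF) then inverts C6 and installs the acrylate in one step. This comes back to the route at 9.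

Step 11. Most likely to go wrong: deprotonation α to the lactone carbonyl by the aryllithium, followed by β-elimination of the C4 silanolate, or a second addition if the lithium hemiketal collapses early. The fallback uses the aldehyde oxidation level and a less basic nucleophile. It sets out from 13: iBu2AlH in CH2Cl2 at −78 °C should give the lactol F3. The Grignard reagent F4, made from 15 and Mg in THF and used in excess at 0 °C to rt, should open the lactol through its aldehyde form and add to it. This comes back to the route at 18 and bypasses 17.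

## Further compounds

F0 | step 13 | none | none
F1 | step 8 | 3,4-epoxy-6-[(S)-1-(TIPSO)-2-[4-(TIPSO)phenyl]ethyl]tetrahydro-2H-pyran-2-one, oxirane oxygen trans to the C6 side chain, C6 and C7 as in 10 | O=C1[C@@H]2O[C@@H]2C[C@@H]([C@@H](O[Si](C(C)C)(C(C)C)C(C)C)Cc2ccc(O[Si](C(C)C)(C(C)C)C(C)C)cc2)O1
F2 | step 5 | (2S,3R)-2-(TIPSO)-1-[4-(TIPSO)phenyl]hex-5-en-3-ol | C=CC[C@@H](O)[C@@H](O[Si](C(C)C)(C(C)C)C(C)C)Cc1ccc(O[Si](C(C)C)(C(C)C)C(C)C)cc1
F3 | step 11 | (4R,6S)-4-(TBSO)-6-[(S)-1-(TIPSO)-2-[4-(TIPSO)phenyl]ethyl]tetrahydro-2H-pyran-2-ol (lactol, both anomers) | OC1C[C@H](O[Si](C)(C)C(C)(C)C)C[C@@H]([C@@H](O[Si](C(C)C)(C(C)C)C(C)C)Cc2ccc(O[Si](C(C)C)(C(C)C)C(C)C)cc2)O1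
F4 | step 11 | [3-methoxy-4-(TIPSO)phenyl]magnesium bromide | COc1cc([Mg]Br)ccc1O[Si](C(C)C)(C(C)C)C(C)C
A1 | alternative 1 | 2-(tert-butyldimethylsilyl)-1,3-dithiane | CC(C)(C)[Si](C)(C)C1SCCCS1
A2 | alternative 1 | 2-[4-(benzyloxy)-3-methoxyphenyl]oxirane (either enantiomer or the racemate) | COc1cc(C2CO2)ccc1OCc1ccccc1
A3 | alternative 1 | (S)-2-[(S)-1-(benzyloxy)-2-[4-(benzyloxy)phenyl]ethyl]oxirane | C1O[C@@H]1[C@@H](OCc1ccccc1)Cc1ccc(OCc2ccccc2)cc1
A4 | alternative 1 | C4 dithiane of the full chain: C2 OTBS (both epimers), C6 hydroxyl, C7 benzyl ether, benzyl-protected phenols | COc1cc(C(O[Si](C)(C)C(C)(C)C)CC2(C[C@H](O)[C@@H](OCc3ccccc3)Cc3ccc(OCc4ccccc4)cc3)SCCCS2)ccc1OCc1ccccc1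
A5 | alternative 2 | (E)-4-[4-(benzyloxy)-3-methoxyphenyl]-2-(triethylsilyloxy)buta-1,3-diene | C=C(O[Si](CC)(CC)CC)/C=C/c1ccc(OCc2ccccc2)c(OC)c1
A6 | alternative 2 | (S)-3-[4-(benzyloxy)phenyl]-2-(tert-butyldimethylsilyloxy)propanal | O=C[C@@H](O[Si](C)(C)C(C)(C)C)Cc1ccc(OCc2ccccc2)cc1
A7 | alternative 2 | 2,6-cis 3,6-dihydro-2H-pyran with a C4 triethylsilyl enol ether (C3=C4), C7 OTBS and benzyl-protected phenols | COc1cc([C@H]2C=C(O[Si](CC)(CC)CC)C[C@@H]([C@@H](O[Si](C)(C)C(C)(C)C)Cc3ccc(OCc4ccccc4)cc3)O2)ccc1OCc1ccccc1
A8 | alternative 3 | (4S,5S)-5-(benzyloxy)-6-[4-(benzyloxy)phenyl]-4-[[4-(benzyloxy)-3-methoxybenzyl]oxy]hex-1-en-2-yl acetate | C=C(OC(C)=O)C[C@H](OCc1ccc(OCc2ccccc2)c(OC)c1)[C@@H](OCc1ccccc1)Cc1ccc(OCc2ccccc2)cc1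
A9 | alternative 3 | 2,6-cis tetrahydropyran-4-one with C7 benzyl ether and benzyl-protected phenols | COc1cc([C@H]2CC(=O)C[C@@H]([C@@H](OCc3ccccc3)Cc3ccc(OCc4ccccc4)cc3)O2)ccc1OCc1ccccc1
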